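## Retrosynthetic overview

1. Both rings are closed in the last step: cutting C5–C6 and C4–O(lactone) leads back to an acyclic (3S)-peroxyketal acid. The 1,2-dioxane closes first (peroxycarbenium/alkene C–C bond), and the γ-lactone closes immediately after in the same flask (carboxyl capture of the C4 cation).
2. The peroxyketal acid comes from a β-peroxy aldehyde (Pinnick oxidation), made by enantioselective peroxy-Michael addition of the side-chain α-methoxy hydroperoxide to (E)-4-methylpenta-2,4-dienal. This sets C3; C4 and C6 are relayed from C3 in the ring-forming step.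
3. The α-methoxy hydroperoxide comes from (9E,11E)-12-phenyldodeca-9,11-dien-2-one, made from 8-oxononanal and diethyl cinnamylphosphonate (HWE); 8-oxononanal comes from 9-decen-2-one (ozonolysis).
4. The dienal comes from methacrolein and formylmethylene-triphenylphosphorane (Wittig).

Assumption: positions are numbered from the lactone carbonyl (C1; peroxide on C3 and C6, lactone oxygen on C4); carbon building blocks are numbered as reactants, while reagents that deliver only heteroatoms or a one-carbon acetal unit are given on the reagent line.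

## Route

Step 1
Reactants: 1 dec-9-en-2-one
Product: 3 8-oxononanal, via ozonide 2 (not isolated)
Conditions: O3, CH2Cl2, −78 °C; then PPh3, −78 °C → rt
Reagents that add atoms: ozone, [O-][O+]=O
Why: Ozonolysis of the only C=C and reductive cleavage of ozonide 2 gives the keto-aldehyde with the ketone untouched; no stereocenter is formed.

Step 2
Reactants: 4 diethyl [(2E)-3-phenylprop-2-en-1-yl]phosphonate; 3 8-oxononanal
Product: 6 (9E,11E)-12-phenyldodeca-9,11-dien-2-one, via lithiated phosphonate 5 (not isolated)
Conditions: LiHMDS (1.0 equiv), THF, −78 °C; then slow addition of 3, −78 → 0 °C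
Reagents that add atoms: none
Why: Horner–Wadsworth–Emmons olefination with a semi-stabilised allylic phosphonate anion forms the new C9=C10 bond E-selectively (the styryl bond stays E), and the aldehyde reacts far faster than the methyl ketone at low temperature.

Step 3
Reactants: 6 (9E,11E)-12-phenyldodeca-9,11-dien-2-one
Product: 8 (9E,11E)-2-hydroperoxy-2-methoxy-12-phenyldodeca-9,11-diene (racemic at C2), via dimethyl ketal 7 (not isolated)
Conditions: HC(OMe)3 (5 equiv), CSA (2 mol%), rt; evaporate; then anhydrous H2O2 in Et2O (1.5 equiv), CSA (2 mol%), 0 °C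
Reagents that add atoms: trimethyl orthoformate, COC(OC)OC; hydrogen peroxide, OO
Why: Acid-catalysed ketalisation followed by perketal exchange (the oxocarbenium ion is captured by the α-effect nucleophile H2O2, kept near stoichiometric to stop at the mono-hydroperoxide) is the standard entry to α-alkoxy hydroperoxides; the new ketal centre is racemic and is planarised again in step 7.

Step 4
Reactants: 9 methacrolein (3 equiv); 10 (triphenylphosphoranylidene)acetaldehyde
Product: 11 (2E)-4-methylpenta-2,4-dienal
Conditions: PhMe, 70 °C, sealed vessel; distil (volatile; kept as a cold solution)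
Reagents that add atoms: none
Why: Wittig olefination with the stabilised formyl ylide gives the E-enal, and excess methacrolein suppresses a second homologation; no stereocenter is formed.

Step 5
Reactants: 11 (2E)-4-methylpenta-2,4-dienal; 8 (9E,11E)-2-hydroperoxy-2-methoxy-12-phenyldodeca-9,11-diene
Product: 12 (3S)-3-{[(9E,11E)-2-methoxy-12-phenyldodeca-9,11-dien-2-yl]peroxy}-4-methylpent-4-enal (about 1:1 epimers at the peroxyketal carbon)
Conditions: (S)-α,α-diphenylprolinol TMS ether (10 mol%), PhCO2H (10 mol%), PhMe, −20 °C
Reagents that add atoms: none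
Why: Iminium-catalysed enantioselective peroxy-Michael addition (β-peroxidation of an enal by an α-alkoxy hydroperoxide) in which the diarylmethyl group of the (S)-catalyst blocks one face of the s-trans iminium ion so that the peroxide oxygen adds to C3 to give 3S (sense assigned from the same catalyst's β-oxygenation of enals, to be confirmed on the first batch), with 1,4-addition preferred at the more electrophilic β-carbon and the acid co-catalyst protonating the enamine before it can close to an epoxide.

Step 6
Reactants: 12 (3S)-peroxy aldehyde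
Product: 13 (3S)-3-{[(9E,11E)-2-methoxy-12-phenyldodeca-9,11-dien-2-yl]peroxy}-4-methylpent-4-enoic acid (about 1:1 epimers at the peroxyketal carbon; used at once)
Conditions: NaClO2, NaH2PO4, 2-methyl-2-butene (20 equiv), t-BuOH/H2O, 0 °C, short reaction time
Reagents that add atoms: sodium chlorite, [Na+].[O-]Cl=O
Why: Pinnick oxidation converts only the aldehyde, the scavenger protects the alkenes from HOCl, the cold buffered medium spares the peroxyketal, and C3 is not touched.

Step 7
Reactants: 13 (3S)-peroxyketal acid
Product: 16 plakortolide R, via peroxycarbenium ion 14 (not isolated), via tertiary dioxanyl cation 15 (not isolated)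
Conditions: TMSOTf (0.2 equiv), 4 Å MS, CH2Cl2 (0.01 M), −78 → −40 °C; Et3N quench; chromatography
Reagents that add atoms: none
Why: Proposed new method: ionisation of the methoxy peroxyketal gives peroxycarbenium ion 14, the isopropenyl CH2 (C5) adds 6-endo through a chair (C3 side chain and the long C6 chain equatorial, C6 methyl axial) to give tertiary cation 15, and the tethered carboxyl captures C4 on the only face it can reach and releases the proton that turns the catalyst over, so C4–O is cis to C2 by ring constraint and C6 follows from the chair preference (moderate dr expected, C6 epimer removed by chromatography); the closest known reaction types are the Lewis-acid peroxycarbenium–alkene cyclisation to halide-capped 1,2-dioxanes and Prins cyclisations terminated by a carboxyl group.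

## Compound list

1 | dec-9-en-2-one | CC(=O)CCCCCCC=C | starting material
2 | 8-(1,2,4-trioxolan-3-yl)octan-2-one (ozonide) | CC(=O)CCCCCCC1OCOO1 | intermediate (not isolated)
3 | 8-oxononanal | CC(=O)CCCCCCC=O | intermediate
4 | diethyl [(2E)-3-phenylprop-2-en-1-yl]phosphonate | CCOP(=O)(OCC)C/C=C/c1ccccc1 | starting material
5 | lithiated diethyl cinnamylphosphonate | [Li+].CCOP(=O)(OCC)[CH-]/C=C/c1ccccc1 | intermediate (not isolated)
6 | (9E,11E)-12-phenyldodeca-9,11-dien-2-one | CC(=O)CCCCCC/C=C/C=C/c1ccccc1 | intermediate
7 | (9E,11E)-2,2-dimethoxy-12-phenyldodeca-9,11-diene | CC(OC)(OC)CCCCCC/C=C/C=C/c1ccccc1 | intermediate (not isolated)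
8 | (9E,11E)-2-hydroperoxy-2-methoxy-12-phenyldodeca-9,11-diene (racemic at C2) | CC(OC)(OO)CCCCCC/C=C/C=C/c1ccccc1 | intermediate
9 | methacrolein | CC(=C)C=O | starting material
10 | (triphenylphosphoranylidene)acetaldehyde | O=CC=P(c1ccccc1)(c1ccccc1)c1ccccc1 | starting material
11 | (2E)-4-methylpenta-2,4-dienal | C=C(C)/C=C/C=O | intermediate
12 | (3S)-3-{[(9E,11E)-2-methoxy-12-phenyldodeca-9,11-dien-2-yl]peroxy}-4-methylpent-4-enal (epimers at the peroxyketal carbon) | O=CC[C@@H](C(C)=C)OOC(C)(OC)CCCCCC/C=C/C=C/c1ccccc1 | intermediate
13 | (3S)-3-{[(9E,11E)-2-methoxy-12-phenyldodeca-9,11-dien-2-yl]peroxy}-4-methylpent-4-enoic acid (epimers at the peroxyketal carbon) | OC(=O)C[C@@H](C(C)=C)OOC(C)(OC)CCCCCC/C=C/C=C/c1ccccc1 | intermediate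
14 | peroxycarbenium ion from 13 (C6=O+ attached through O–O to C3) | OC(=O)C[C@@H](C(C)=C)O[O+]=C(C)CCCCCC/C=C/C=C/c1ccccc1 | intermediate (not isolated)
15 | (3S,6S)-3-(carboxymethyl)-4,6-dimethyl-6-[(7E,9E)-10-phenyldeca-7,9-dien-1-yl]-1,2-dioxan-4-yl cation | C[C@]1(CCCCCC/C=C/C=C/c2ccccc2)C[C+](C)[C@H](CC(O)=O)OO1 | intermediate (not isolated)
16 | plakortolide R: (3S,4S,6S) cis-fused 1,2-dioxane/γ-lactone, 4-methyl, 6-methyl, 6-[(7E,9E)-10-phenyldeca-7,9-dien-1-yl] | C[C@]1(CCCCCC/C=C/C=C/c2ccccc2)C[C@]2(C)OC(=O)C[C@@H]2OO1 | target

## Step count and risks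

Total steps: 7. Longest linear sequence: 6 (steps 1, 2, 3, 5, 6, 7).

**Step 7 (ring-forming cascade).** The acid-sensitive phenyldiene may not survive the Lewis acid, and the C6 selectivity may be low. The fallback takes the diene out of the cascade and installs it last; it sets out from 1 and comes back at 16. Ketone 1 is ketalised as in step 3 to 9,9-dimethoxydec-1-ene F1 and exchanged with H2O2 to 9-hydroperoxy-9-methoxydec-1-ene F2. Peroxy-Michael addition of F2 to 11 under the step 5 conditions gives (3S)-3-[(2-methoxydec-9-en-2-yl)peroxy]-4-methylpent-4-enal F3, and Pinnick oxidation gives the corresponding pent-4-enoic acid F4. The same TMSOTf cyclisation, now with only an inert terminal alkene in the chain, gives the 6-(oct-7-en-1-yl) peroxylactone F5. Cross-metathesis of F5 with (E)-buta-1,3-dien-1-ylbenzene F6 (Hoveyda–Grubbs II, CH2Cl2, 40 °C; the neutral Ru carbene tolerates the dialkyl peroxide) then gives 16.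

**Step 5 (asymmetric peroxidation).** Epoxidation, 1,6-addition or low ee with this small hydroperoxide are all possible. The fallback replaces asymmetric catalysis by an ene reaction plus resolution; it sets out from 7 (isolated after neutralisation) and comes back at 13, so step 6 is also bypassed. 4-Methylpent-3-enoic acid F7 is photo-oxygenated (O2, TPP, hν, CH2Cl2, 0 °C; Schenck ene reaction) to racemic 3-hydroperoxy-4-methylpent-4-enoic acid F8, which is freed from the regioisomeric ene product by chromatography. Preparative chiral SFC gives (3S)-3-hydroperoxy-4-methylpent-4-enoic acid F9. Perketal exchange of F9 onto 7 (PPTS cat., CH2Cl2, 0 °C) gives 13.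

**Step 6 (Pinnick oxidation).** The peroxyketal may hydrolyse in the acidic aqueous buffer. The fallback moves the oxidation to after the cyclisation; it sets out from 12 and comes back at 16. Aldehyde 12 is submitted directly to the step 7 conditions. The aldehyde oxygen captures the C4 cation and the released methanol caps the resulting oxocarbenium ion, giving the bicyclic methyl lactol ether F10. Mild hydrolysis (AcOH/H2O/THF) gives lactol F11, and TEMPO/PhI(OAc)2 (CH2Cl2, rt) oxidises it to 16.

## Further compounds

F1 | step 7 | 9,9-dimethoxydec-1-ene | CC(OC)(OC)CCCCCCC=C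
F2 | step 7 | 9-hydroperoxy-9-methoxydec-1-ene (racemic) | CC(OC)(OO)CCCCCCC=C
F3 | step 7 | (3S)-3-[(2-methoxydec-9-en-2-yl)peroxy]-4-methylpent-4-enal | O=CC[C@@H](C(C)=C)OOC(C)(OC)CCCCCCC=C
F4 | step 7 | (3S)-3-[(2-methoxydec-9-en-2-yl)peroxy]-4-methylpent-4-enoic acid | OC(=O)C[C@@H](C(C)=C)OOC(C)(OC)CCCCCCC=C
F5 | step 7 | (3S,4S,6S) cis-fused 1,2-dioxane/γ-lactone, 4-methyl, 6-methyl, 6-(oct-7-en-1-yl) | C[C@]1(CCCCCCC=C)C[C@]2(C)OC(=O)C[C@@H]2OO1
F6 | step 7 | (E)-buta-1,3-dien-1-ylbenzene | C=C/C=C/c1ccccc1
F7 | step 5 | 4-methylpent-3-enoic acid | CC(C)=CCC(=O)O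
F8 | step 5 | 3-hydroperoxy-4-methylpent-4-enoic acid (racemic) | C=C(C)C(OO)CC(=O)O
F9 | step 5 | (3S)-3-hydroperoxy-4-methylpent-4-enoic acid | OC(=O)C[C@@H](C(C)=C)OO
F10 | step 6 | methyl lactol ether of 16 (lactone C=O replaced by CH(OMe), anomeric mixture) | C[C@]1(CCCCCC/C=C/C=C/c2ccccc2)C[C@]2(C)OC(OC)C[C@@H]2OO1
F11 | step 6 | lactol of 16 (lactone C=O replaced by CH(OH), anomeric mixture) | C[C@]1(CCCCCC/C=C/C=C/c2ccccc2)C[C@]2(C)OC(O)C[C@@H]2OO1
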